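**Retrosynthetic overview**
- Supply of the acid partner: 4-hydroxyphenylacetic acid 1 is mono-brominated ortho to OH to give 3-bromo-4-hydroxyphenylacetic acid 2, which is ring A carrying the future bridge carbon with a CO2H handle on it.
- Key disconnection: the bond between the bridging CH2 and the ring carbon para to OH (C4) of 2,6-dibromophenol 3 (ring B). Anodic decarboxylation of 2 releases p-quinone methide 4, which C4 of 3 captures to give target 5 directly.
- Enabling feature: in ring A the OH-bearing carbon is para to the carbon that carries the CH2 bridge, so loss of two electrons and CO2 turns the bridge carbon into the exocyclic =CH2 of a p-quinone methide. In ring B both carbons ortho to OH carry Br, so C4 is the only nucleophilic ring carbon.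
- No ring is formed: both benzene rings are bought intact, and the CO2H group is the only auxiliary group, lost as CO2 in the bond-forming step.

Key step: step 2

Remark: the target has no stereogenic element (a CH2 bridge between two planar rings), so it is achiral and "single enantiomer" is taken to mean the constitution as drawn; no step has to set or protect configuration.

**Step 1**
Reactants: 1 4-hydroxyphenylacetic acid
Product: 2 3-bromo-4-hydroxyphenylacetic acid
Conditions: Br2 (1.0 equiv, dropwise), AcOH, 15 °C to rt
Reagents that add atoms: bromine, BrBr
Why: Electrophilic aromatic bromination; OH directs ortho because the para position is blocked by the CH2CO2H group, and one equivalent of Br2 should stop at the mono-bromide because the first bromine deactivates the ring.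

**Step 2**
Reactants: 2 3-bromo-4-hydroxyphenylacetic acid; 3 2,6-dibromophenol (4 equiv, excess recoverable)
Product: 5 2,6-dibromo-4-[(3-bromo-4-hydroxyphenyl)methyl]phenol, via 2-bromo-p-quinone methide 4 (not isolated)
Conditions: graphite anode, Pt cathode, undivided cell, constant current (about 5 mA cm−2, 2.0–2.2 F per mol of 2), 2,4,6-collidine (0.2 equiv), nBu4NPF6 (0.1 M), HFIP, 2 at 0.05 M, 20 °C
Reagents that add atoms: none
Why: Proposed new method: anodic two-electron oxidation of the phenol ring of 2 (the more electron-rich phenol in the cell: one Br and a para-alkyl group, against two Br and no alkyl group in 3) should be followed by loss of CO2 and a proton from the CH2CO2H group para to the oxidised oxygen (pseudo-Kolbe/Hofer–Moest fragmentation) to give p-quinone methide 4, whose exocyclic CH2, activated by hydrogen bonding to HFIP, should be attacked by C4 of 3 in a Friedel–Crafts 1,6-addition that rearomatises both rings. The closest known reaction types are the anodic non-Kolbe decarboxylation of 4-methoxyphenylacetic acids to benzylic cations that are trapped by O-nucleophiles, and the acid- or HFIP-promoted para-C-benzylation of phenols by p-quinone methides and 4-hydroxybenzyl alcohols; joining the two into a decarboxylative C–C cross-coupling of two free phenols is the untested part. No ring is closed and no stereocentre is formed, so only chemo- and regioselectivity matter. Chemoselective oxidation of 2 beside excess 3 should follow from its lower oxidation potential and from the sub-stoichiometric collidine going to the carboxylic acid, the strongest acid present, while the irreversible CO2 loss gives oxidised 2 a fast exit that oxidised 5 lacks. Regioselectivity in 3 is fixed by the Br atoms on both carbons ortho to OH, which leave the para carbon as the only activated position, and O-alkylation or capture by HFIP gives 4-hydroxybenzyl ethers that should re-ionise to 4 under the conditions; self-alkylation of 2 or 5 at the free carbon ortho to OH is held back by the excess of 3 and by the low stationary concentration of 4 set by the current. Protons are reduced to H2 at the Pt cathode well before the aryl bromides, so no chemical oxidant is needed and the three C–Br bonds should survive.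

**Compound list**
1 | 4-hydroxyphenylacetic acid | OC(=O)Cc1ccc(O)cc1 | starting material
2 | 3-bromo-4-hydroxyphenylacetic acid | OC(=O)Cc1ccc(O)c(Br)c1 | intermediate
3 | 2,6-dibromophenol | Oc1c(Br)cccc1Br | starting material
4 | 2-bromo-4-methylidenecyclohexa-2,5-dien-1-one (2-bromo-p-quinone methide) | C=C1C=CC(=O)C(Br)=C1 | intermediate
5 | 2,6-dibromo-4-[(3-bromo-4-hydroxyphenyl)methyl]phenol | Oc1ccc(Cc2cc(Br)c(O)c(Br)c2)cc1Br | target

**Totals**
Total step count: 2. Longest linear sequence: 2 steps (1 → 2 → 5; 3 enters as a purchased material).

**Steps most likely to fail** (the route has only two steps, so both are treated)

1. Step 2 (proposed new method). The anode may not discriminate well enough: competitive oxidation of 3 or re-oxidation of product 5 would lead to phenol–phenol C–C/C–O coupling or further benzylic oxidation, and the quinone methide may oligomerise with its own precursor instead of being captured by 3. The fallback uses known chemistry, sets out from 3 and comes back to the route at 5. Purchased 3-bromo-4-hydroxybenzaldehyde F1 would be reduced (NaBH4, MeOH, 0 °C) to 3-bromo-4-hydroxybenzyl alcohol F2. F2 would then be added slowly to excess 3 with catalytic TfOH in HFIP at rt. This is the acid-catalysed Friedel–Crafts para-benzylation of a phenol by a 4-hydroxybenzyl alcohol (bisphenol-type condensation), forming the same CH2–C4 bond without any electron transfer at the phenols.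

2. Step 1. Bromination may not stop cleanly at one bromine, giving the 3,5-dibromo acid beside unreacted 1 in a mixture that is hard to purify by crystallisation. The fallback buys the bromine already in place and forms the side chain instead. It sets out from no numbered compound (purchased 2-bromophenol F3 takes the place of 1) and comes back to the route at 2. F3 would be condensed with glyoxylic acid (OC(=O)C=O; aqueous NaOH, 20–40 °C), an electrophilic hydroxyalkylation para to OH, to give racemic 3-bromo-4-hydroxymandelic acid F4. Ionic hydrogenation of the benzylic hydroxyl of F4 (Et3SiH, TFA, 50 °C) should then give 2.

**Further compounds**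
F1 | step 2 | 3-bromo-4-hydroxybenzaldehyde (purchased) | O=Cc1ccc(O)c(Br)c1
F2 | step 2 | 3-bromo-4-hydroxybenzyl alcohol | OCc1ccc(O)c(Br)c1
F3 | step 1 | 2-bromophenol (purchased) | Oc1ccccc1Br
F4 | step 1 | 3-bromo-4-hydroxymandelic acid (racemic) | OC(C(=O)O)c1ccc(O)c(Br)c1
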